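The constants are made up; what happens was integrated by code.

I carry one ratio here: the rate constant at which the substrate's pool feeds intermediate D, over the one at which intermediate D leaves for target.

in all of them: partner 1.04 M; time 20 min
- north-east: substrate 0.30 M
- south-west: substrate 0.80 M
- north-west: substrate 2.5 M

    substrate ⇌ intermediate C (K1 = 2.1, k1 = 0.14 /min)
    substrate → intermediate B (k2 = 0.11 /min)
    substrate + target ⇌ idle adduct, settled at all times (K3 = 0.76 /M)
    substrate → decomposition product (k4 = 2.3 × 10⁻⁴ /min)
    substrate + partner ⇌ intermediate A (K5 = 0.41 /M, k5 = 0.56 /M/min)
    intermediate D → target (k6 = 0.027 /min)
    intermediate B ⇌ intermediate D (K7 = 8.2, k7 = 0.51 /min)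

- percentages count the substrate that a species holds: one idle adduct counts as two
- target is meant together with its idle adduct
- in an amount of target, one idle adduct counts as one target
- the concentration of target that is asked is that of its free form alone
- "hardly changes" means that all values lie within two and a half points (for a concentration: within two and a half percent of the largest)
- run time (north-east): 20 min

* [target] (only what is free in solution) at the end for north-east, south-west, north-west, in this order
* how that number moves from the first to the last of them (falls, then rises / rises all the way / falls all the way / hardly changes / rises, then falls)

I run the north-east flask in slow motion. In the first instants the partner takes up substrate, with a forward half-life of 1.2 min against 6.3 min for the turning into intermediate B. Intermediate C comes to balance with substrate at a half-time of 3.35 min.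

In the middle, substrate, intermediate A and intermediate C behave as one pool. The free substrate in it feeds intermediate B, so the pool drains with a smaller constant than the step itself:

drain constant = 0.11 /min / (1 + 2.1 + 0.41 /M × 1.04 M) = 0.0312 /min

Intermediate B is a brief stop, because it moves on much faster than the pool drains. So I pass over it.

Towards the end, the exit from intermediate D matters. My hand-over ratio, the drain constant over the exit constant, is:

hand-over ratio = 0.0312 /min / 0.027 /min = 1.16

The two constants lie close, so neither step is the rate-limiting step. Both are first order, and the partner charge is the same in the three flasks, so I take one share of target for each. With a the drain constant and b the exit constant: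

share = 1 − (b·exp(−a·t) − a·exp(−b·t)) / (b − a) = 11.5% at 20 min

The idle adduct then trims free target. I put free substrate at 15.2% of the charge:

free target = share × charge / (1 + 0.76 /M × free substrate)

This gives 0.0335 M in the north-east flask, 0.0845 M in the south-west flask and 0.224 M in the north-west flask, a steady rise.

The forecast gives 0.089 M, 0.23 M and 0.66 M, and says the number rises all the way. Its grounds are “About 30% of the substrate reaches the target in 20 min at every loading”. It holds 30% where I hold 11.5%, and we agree on the shape.

The flasks give 0.0377 M, 0.0974 M and 0.278 M, and the number rises all the way. In the north-east flask at 20.0 min, intermediate D is made 1.27 times faster than it is used up, each step taken net, and it holds 34.9% of the substrate charged against 12.8% in target. That is a momentary ratio of rates, not my ratio of constants, which stands at 1.16 for this flask. In the north-west flask, with 91% of the partner left, the ratio reckons 1.17, and at 20.0 min intermediate D holds 34.8%.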